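**Plan**

1. Cuts, in retrosynthetic order: (a) the two aryl–CHO bonds; (b) C-9'–isobutyl and C-9'–H, then C-9'–C-9a' and the aryl–O bond of the pyran ring; (c) in the cyclohexene, the C=C between the vinylic CH and the isopropyl-bearing carbon together with the ring CH2–CH2 bond; (d) the bond from the quaternary carbon to the CH(CH3) carbon.
2. Forward: a bought cyclopentanone ring gains its quaternary carbon by [3,3] rearrangement, the spiro-cyclohexene is annulated, then the pyran ring is built onto a bought fluoroarene (ether first, C–C second); the formyl groups come last.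
3. Enabling feature: in the six-membered carbocycle the spiro carbon carries the vinylic CH, which can be stored as a non-enolisable aldehyde, and, through the methyl-bearing CH, a ring CH2 that can be unveiled as a primary radical by loss of CO2. The two remaining ring atoms, C(i-Pr)= and its CH2, are an α-isopropylvinylphosphonium, so one radical addition/olefination event closes the ring and leaves no functional group behind.
4. Stereochemistry: spiro carbon and CH(CH3) from a catalytic enantioselective Claisen rearrangement ((Z)-crotyl ether, chair); O–CH from a substrate-controlled Luche reduction; the methyl-bearing ring-fusion carbon from the oxygen tether (cis fusion); the benzylic carbon from hydride delivery to the convex face.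
5. Helpers: CO2H (leaves as CO2) and PPh3 (leaves as Ph3P=O) in the key step, a dioxolane on C-1, methyl ethers on the arene.

Key step: step 10

Remark: (Z)-but-2-en-1-ol, 2-fluoro-4,6-dimethoxybenzaldehyde and isobutyllithium are taken as purchasable; locants C-1 to C-10 are those of the spiro[4.5]decane ring of 20 (C-1 carbonyl carbon, C-5 spiro carbon, C-6=C-7 alkene, C-10 methyl-bearing carbon), and primed locants from 26 on are those of cyclopenta[b]chromene.

**Step 1**
Reactants: 1 3-methylbutan-2-one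
Product: 3 3-methylbut-1-en-2-yl trifluoromethanesulfonate, via lithium enolate 2 (not isolated)
Conditions: LiN(i-Pr)2, THF, −78 °C; then PhNTf2, −78 → 0 °C
Reagents that add atoms: N-phenylbis(trifluoromethanesulfonimide), O=S(=O)(N(c1ccccc1)S(=O)(=O)C(F)(F)F)C(F)(F)F
Why: Kinetic deprotonation of the methyl ketone at its CH3 group and O-sulfonylation of the terminal enolate (enol triflate formation) should give the 1,1-disubstituted vinyl triflate.

**Step 2**
Reactants: 3 3-methylbut-1-en-2-yl trifluoromethanesulfonate; 4 triphenylphosphine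
Product: 5 (3-methylbut-1-en-2-yl)triphenylphosphonium trifluoromethanesulfonate
Conditions: Pd(PPh3)4 (3 mol %), THF, reflux
Reagents that add atoms: none
Why: C–P coupling of a vinyl triflate with PPh3 under zerovalent palladium catalysis (oxidative addition, then reductive elimination of the phosphonium) is an established route to α-substituted vinylphosphonium triflates.

**Step 3**
Reactants: 6 methyl 2-oxocyclopentane-1-carboxylate; 7 (Z)-but-2-en-1-ol
Product: 8 methyl 2-[(2Z)-but-2-en-1-yloxy]cyclopent-1-ene-1-carboxylate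
Conditions: PPh3, DIAD, toluene, 0 °C → rt
Reagents that add atoms: none
Why: The Mitsunobu reaction of a cyclic β-ketoester with a primary allylic alcohol alkylates the enol oxygen, and the SN2 displacement keeps the (Z)-alkene.

**Step 4**
Reactants: 8 methyl 2-[(2Z)-but-2-en-1-yloxy]cyclopent-1-ene-1-carboxylate
Product: 9 methyl (1S)-1-[(2R)-but-3-en-2-yl]-2-oxocyclopentane-1-carboxylate
Conditions: chiral C2-symmetric guanidinium tetrakis[3,5-bis(trifluoromethyl)phenyl]borate (hydrogen-bond-donor catalyst, 20 mol %, the enantiomer that gives the (1S) ester), hexanes, 40 °C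
Reagents that add atoms: none
Why: In this catalytic enantioselective Claisen rearrangement of an O-allyl β-ketoester the catalyst selects the face of the ring enol ether (quaternary carbon S), and the chair transition state with the (Z)-methyl group axial relays the alkene geometry into the (R) methine.

**Step 5**
Reactants: 9 methyl (1S)-1-[(2R)-but-3-en-2-yl]-2-oxocyclopentane-1-carboxylate
Product: 10 methyl (6S)-6-[(2R)-but-3-en-2-yl]-1,4-dioxaspiro[4.4]nonane-6-carboxylate
Conditions: (Me3SiOCH2)2, Me3SiOTf (cat.), CH2Cl2, −78 → −20 °C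
Reagents that add atoms: 1,2-bis(trimethylsilyloxy)ethane, C[Si](C)(C)OCCO[Si](C)(C)C
Why: Ketalisation by silyl transfer works on hindered ketones and masks C-1, so that the later aldehyde on the same quaternary carbon is not part of a β-ketoaldehyde.

**Step 6**
Reactants: 10 methyl (6S)-6-[(2R)-but-3-en-2-yl]-1,4-dioxaspiro[4.4]nonane-6-carboxylate
Product: 12 methyl (6S)-6-[(2R)-4-hydroxybutan-2-yl]-1,4-dioxaspiro[4.4]nonane-6-carboxylate, via B-alkyl-9-BBN adduct 11 (not isolated)
Conditions: 9-BBN, THF, 0 °C → rt; then NaOH, H2O2, 0 °C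
Reagents that add atoms: hydrogen peroxide, OO
Why: Hydroboration–oxidation with the bulky dialkylborane puts oxygen on the terminal carbon of the monosubstituted alkene and leaves the hindered ester and the ketal alone.

**Step 7**
Reactants: 12 methyl (6S)-6-[(2R)-4-hydroxybutan-2-yl]-1,4-dioxaspiro[4.4]nonane-6-carboxylate
Product: 13 (3R)-3-[(6R)-6-(hydroxymethyl)-1,4-dioxaspiro[4.4]nonan-6-yl]butan-1-ol
Conditions: LiAlH4, THF, 0 °C → rt
Reagents that add atoms: none
Why: Hydride reduction of the hindered ester gives the neopentyl alcohol, and any lactone formed from 12 converges on the same diol.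

**Step 8**
Reactants: 13 (3R)-3-[(6R)-6-(hydroxymethyl)-1,4-dioxaspiro[4.4]nonan-6-yl]butan-1-ol
Product: 14 (2'R,4''R)-4''-methyldispiro[1,3-dioxolane-2,1'-cyclopentane-2',3''-oxan]-6''-one
Conditions: TEMPO (cat.), PhI(OAc)2, CH2Cl2, rt
Reagents that add atoms: none
Why: In this oxoammonium oxidative lactonisation of a 1,5-diol the unhindered primary alcohol is oxidised first, the aldehyde is trapped as a lactol by the neopentyl hydroxyl and oxidised on to the δ-lactone, so only the chain terminus reaches the acid level.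

**Step 9**
Reactants: 14 (2'R,4''R)-4''-methyldispiro[1,3-dioxolane-2,1'-cyclopentane-2',3''-oxan]-6''-one
Product: 16 (3R)-3-[(6R)-6-formyl-1,4-dioxaspiro[4.4]nonan-6-yl]butanoic acid, via lithium hydroxy-carboxylate 15 (not isolated)
Conditions: LiOH, THF/H2O, rt; then TEMPO (cat.), KBr, NaOCl, NaHCO3, CH2Cl2/H2O, 0 °C; then HCl to pH 3–4, 0 °C
Reagents that add atoms: lithium hydroxide, [Li+].[OH-]
Why: Saponification opens the lactone, and the neopentyl alcohol of the open carboxylate is then oxidised to the aldehyde (oxoammonium oxidation), which has no α-hydrogen and cannot epimerise.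

**Step 10**
Reactants: 16 (3R)-3-[(6R)-6-formyl-1,4-dioxaspiro[4.4]nonan-6-yl]butanoic acid; 5 (3-methylbut-1-en-2-yl)triphenylphosphonium trifluoromethanesulfonate
Product: 19 (5R,10R)-10-methyl-7-(propan-2-yl)spiro[4.5]dec-6-en-1-one ethylene ketal, via caesium carboxylate 17 (not isolated), via phosphonium ylide 18 (not isolated)
Conditions: [Ir(dF(CF3)ppy)2(dtbbpy)]PF6 (1 mol %), Cs2CO3, DMF (0.03 M), blue LEDs, rt
Reagents that add atoms: none
Why: Proposed new method: Carboxylate 17 is oxidised by the photoexcited trivalent-iridium complex and loses CO2; the primary C-9 radical adds (Giese) to the CH2 terminus of the electron-poor vinylphosphonium 5, the tertiary α-phosphonio radical is reduced by the reduced photocatalyst (radical–polar crossover) to ylide 18, and 18 olefinates the aldehyde (Wittig) with loss of Ph3P=O. The closest known reaction types are the photoredox decarboxylative radical addition to vinylphosphonium salts followed by intermolecular Wittig olefination, and the anionic annulation of carbonyl-tethered nucleophiles with vinylphosphonium salts; new here are the ring-forming version, the α-branched acceptor and the neopentyl aldehyde. The cyclohexene closes in the olefination event by 6-exo-trig attack of the ylide carbon on the formyl group and collapse of the oxaphosphetane, so that a two-carbon unit is stitched between C-9 and C-6 (formal [4+2] annulation). No stereocentre is created: C-5 and C-10 pass through unchanged because the aldehyde is non-enolisable and the radical carbon is not stereogenic, and the ring fixes position and geometry of the alkene. The step needs the radical to add intermolecularly before it is reduced or abstracts hydrogen, and the ylide to cyclise before it is protonated: 16 has no alkene or weak C–H bond within reach of C-9, 5 is used in excess, and excess Cs2CO3 keeps the medium basic and can regenerate the ylide from its conjugate acid.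

**Step 11**
Reactants: 19 (5R,10R)-10-methyl-7-(propan-2-yl)spiro[4.5]dec-6-en-1-one ethylene ketal
Product: 20 (5R,10R)-10-methyl-7-(propan-2-yl)spiro[4.5]dec-6-en-1-one
Conditions: 1 M HCl, THF, rt
Reagents that add atoms: water, O
Why: Acid-catalysed acetal hydrolysis frees the ketone, and dilute acid at room temperature should not move the trisubstituted ring alkene.

**Step 12**
Reactants: 20 (5R,10R)-10-methyl-7-(propan-2-yl)spiro[4.5]dec-6-en-1-one
Product: 21 (5R,10R)-10-methyl-2-methylidene-7-(propan-2-yl)spiro[4.5]dec-6-en-1-one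
Conditions: (CH2O)n, N-methylanilinium trifluoroacetate, THF, reflux
Reagents that add atoms: formaldehyde (as paraformaldehyde), C=O
Why: Mannich-type α-methylenation (iminium addition, then β-elimination of the amine) can occur only at C-2, the single enolisable position.

**Step 13**
Reactants: 21 (5R,10R)-10-methyl-2-methylidene-7-(propan-2-yl)spiro[4.5]dec-6-en-1-one
Product: 22 (1R,5R,10R)-10-methyl-2-methylidene-7-(propan-2-yl)spiro[4.5]dec-6-en-1-ol
Conditions: NaBH4, CeCl3·7H2O, MeOH, −78 °C
Reagents that add atoms: none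
Why: In this Luche 1,2-reduction hydride should attack the carbonyl from the face flanked by the flat vinylic C-6, away from the methyl-bearing C-10, which sets (1R) with the hydroxyl syn to C-10.

**Step 14**
Reactants: 22 (1R,5R,10R)-10-methyl-2-methylidene-7-(propan-2-yl)spiro[4.5]dec-6-en-1-ol; 23 2-fluoro-4,6-dimethoxybenzaldehyde
Product: 25 2-{[(1R,5R,10R)-10-methyl-2-methylidene-7-(propan-2-yl)spiro[4.5]dec-6-en-1-yl]oxy}-4,6-dimethoxybenzaldehyde, via sodium alkoxide 24 (not isolated)
Conditions: NaH, DMF, 0 °C; then 23, 0 °C → rt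
Reagents that add atoms: none
Why: Nucleophilic aromatic substitution of the formyl-activated ortho-fluoride forms the aryl–O bond without touching C-1, so its configuration is kept.

**Step 15**
Reactants: 25 2-{[(1R,5R,10R)-10-methyl-2-methylidene-7-(propan-2-yl)spiro[4.5]dec-6-en-1-yl]oxy}-4,6-dimethoxybenzaldehyde
Product: 26 (1R,3a'S,6R,9a'R)-6',8'-dimethoxy-6,9a'-dimethyl-3-(propan-2-yl)-1',2',3a',9a'-tetrahydro-9'H-spiro[cyclohex-2-ene-1,3'-cyclopenta[b]chromen]-9'-one
Conditions: N-mesitylthiazolium salt precatalyst (20 mol %), DBU (40 mol %), 1,4-dioxane, 120 °C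
Reagents that add atoms: none
Why: In this NHC-catalysed intramolecular hydroacylation of an unactivated 1,1-disubstituted alkene (Conia-ene-type addition of the acyl-anion equivalent) the short oxygen tether forces C–C bond formation at C-2 on the face of the ether oxygen, giving the cis-fused chromanone, the quaternary C-9a' and the angular methyl from the methylidene group.

**Step 16**
Reactants: 26 (1R,3a'S,6R,9a'R)-6',8'-dimethoxy-6,9a'-dimethyl-3-(propan-2-yl)-1',2',3a',9a'-tetrahydro-9'H-spiro[cyclohex-2-ene-1,3'-cyclopenta[b]chromen]-9'-one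
Product: 27 (1R,3a'S,6R,9'R,9a'R)-6',8'-dimethoxy-6,9a'-dimethyl-9'-(2-methylpropyl)-3-(propan-2-yl)-1',2',3a',9a'-tetrahydro-9'H-spiro[cyclohex-2-ene-1,3'-cyclopenta[b]chromen]-9'-ol
Conditions: CeCl3, i-BuLi, THF, −78 °C; then 26, −78 → −20 °C
Reagents that add atoms: isobutyllithium, [Li]CC(C)C
Why: 1,2-Addition of a weakly basic organocerium reagent to the hindered, non-enolisable aryl ketone should give the tertiary benzylic alcohol, whose configuration at C-9' (drawn for attack on the convex face) is erased in step 17.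

**Step 17**
Reactants: 27 (1R,3a'S,6R,9'R,9a'R)-6',8'-dimethoxy-6,9a'-dimethyl-9'-(2-methylpropyl)-3-(propan-2-yl)-1',2',3a',9a'-tetrahydro-9'H-spiro[cyclohex-2-ene-1,3'-cyclopenta[b]chromen]-9'-ol
Product: 28 (1R,3a'R,6R,9'R,9a'S)-6',8'-dimethoxy-6,9a'-dimethyl-9'-(2-methylpropyl)-3-(propan-2-yl)-1',2',3a',9a'-tetrahydro-9'H-spiro[cyclohex-2-ene-1,3'-cyclopenta[b]chromene]
Conditions: Et3SiH, CF3CO2H, CH2Cl2, −40 → 0 °C
Reagents that add atoms: none
Why: In this ionic hydrogenation acid ionises the carbinol to a benzylic cation stabilised by three ortho/para oxygens, and Et3SiH delivers hydride to the convex face, anti to the cis-fused cyclopentane and its spiro ring, which sets (9'R) with the isobutyl group on the concave side.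

**Step 18**
Reactants: 28 (1R,3a'R,6R,9'R,9a'S)-6',8'-dimethoxy-6,9a'-dimethyl-9'-(2-methylpropyl)-3-(propan-2-yl)-1',2',3a',9a'-tetrahydro-9'H-spiro[cyclohex-2-ene-1,3'-cyclopenta[b]chromene]
Product: 29 (1R,3a'R,6R,9'R,9a'S)-6,9a'-dimethyl-9'-(2-methylpropyl)-3-(propan-2-yl)-1',2',3a',9a'-tetrahydro-9'H-spiro[cyclohex-2-ene-1,3'-cyclopenta[b]chromene]-6',8'-diol
Conditions: BBr3, CH2Cl2, −78 → 0 °C; cold aq NaHCO3
Reagents that add atoms: none
Why: Lewis-acid cleavage of the two aryl methyl ethers spares the chroman C–O bond, whose secondary carbon lies between two quaternary centres, and the cold bicarbonate quench keeps HBr away from the ring alkene.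

**Step 19**
Reactants: 29 (1R,3a'R,6R,9'R,9a'S)-6,9a'-dimethyl-9'-(2-methylpropyl)-3-(propan-2-yl)-1',2',3a',9a'-tetrahydro-9'H-spiro[cyclohex-2-ene-1,3'-cyclopenta[b]chromene]-6',8'-diol
Product: 31 (1R,3a'R,6R,9'R,9a'S)-6',8'-dihydroxy-6,9a'-dimethyl-9'-(2-methylpropyl)-3-(propan-2-yl)-1',2',3a',9a'-tetrahydro-9'H-spiro[cyclohex-2-ene-1,3'-cyclopenta[b]chromene]-5',7'-dicarbaldehyde, via bis(iminium) salt 30 (not isolated)
Conditions: POCl3, DMF, 0 °C → rt; then aq NaOAc, 50 °C
Reagents that add atoms: N,N-dimethylformamide, CN(C)C=O; water, O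
Why: In this double Vilsmeier–Haack formylation both free ring positions are ortho/para to three oxygens, the reactivity that turns phloroglucinol into its dialdehyde, and the chloroiminium electrophile does not attack an isolated trisubstituted alkene.

**Compound list**

1 | 3-methylbutan-2-one | CC(=O)C(C)C | starting material
2 | lithium 3-methylbut-1-en-2-olate | [Li+].[O-]C(=C)C(C)C | intermediate
3 | 3-methylbut-1-en-2-yl trifluoromethanesulfonate | C=C(OS(=O)(=O)C(F)(F)F)C(C)C | intermediate
4 | triphenylphosphine | c1ccc(cc1)P(c1ccccc1)c1ccccc1 | starting material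
5 | (3-methylbut-1-en-2-yl)triphenylphosphonium trifluoromethanesulfonate | C=C(C(C)C)[P+](c1ccccc1)(c1ccccc1)c1ccccc1.[O-]S(=O)(=O)C(F)(F)F | intermediate
6 | methyl 2-oxocyclopentane-1-carboxylate | COC(=O)C1CCCC1=O | starting material
7 | (Z)-but-2-en-1-ol | C/C=C\CO | starting material
8 | methyl 2-[(2Z)-but-2-en-1-yloxy]cyclopent-1-ene-1-carboxylate | COC(=O)C1=C(OC/C=C\C)CCC1 | intermediate
9 | methyl (1S)-1-[(2R)-but-3-en-2-yl]-2-oxocyclopentane-1-carboxylate | C=C[C@@H](C)[C@@]1(C(=O)OC)CCCC1=O | intermediate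
10 | methyl (6S)-6-[(2R)-but-3-en-2-yl]-1,4-dioxaspiro[4.4]nonane-6-carboxylate | C=C[C@@H](C)[C@@]1(C(=O)OC)CCCC12OCCO2 | intermediate
11 | methyl (6S)-6-[(2R)-4-(9-borabicyclo[3.3.1]nonan-9-yl)butan-2-yl]-1,4-dioxaspiro[4.4]nonane-6-carboxylate | B1(CC[C@@H](C)[C@@]2(C(=O)OC)CCCC23OCCO3)C2CCCC1CCC2 | intermediate
12 | methyl (6S)-6-[(2R)-4-hydroxybutan-2-yl]-1,4-dioxaspiro[4.4]nonane-6-carboxylate | OCC[C@@H](C)[C@@]1(C(=O)OC)CCCC12OCCO2 | intermediate
13 | (3R)-3-[(6R)-6-(hydroxymethyl)-1,4-dioxaspiro[4.4]nonan-6-yl]butan-1-ol | OCC[C@@H](C)[C@@]1(CO)CCCC12OCCO2 | intermediate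
14 | (2'R,4''R)-4''-methyldispiro[1,3-dioxolane-2,1'-cyclopentane-2',3''-oxan]-6''-one | O=C1C[C@@H](C)[C@@]2(CO1)CCCC23OCCO3 | intermediate
15 | lithium (3R)-3-[(6R)-6-(hydroxymethyl)-1,4-dioxaspiro[4.4]nonan-6-yl]butanoate | [Li+].[O-]C(=O)C[C@@H](C)[C@@]1(CO)CCCC12OCCO2 | intermediate
16 | (3R)-3-[(6R)-6-formyl-1,4-dioxaspiro[4.4]nonan-6-yl]butanoic acid | OC(=O)C[C@@H](C)[C@@]1(C=O)CCCC12OCCO2 | intermediate
17 | caesium (3R)-3-[(6R)-6-formyl-1,4-dioxaspiro[4.4]nonan-6-yl]butanoate | [Cs+].[O-]C(=O)C[C@@H](C)[C@@]1(C=O)CCCC12OCCO2 | intermediate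
18 | {(6R)-6-[(6R)-6-formyl-1,4-dioxaspiro[4.4]nonan-6-yl]-2-methylheptan-3-ylidene}triphenyl-λ5-phosphane | CC(C)C(CC[C@@H](C)[C@@]1(C=O)CCCC12OCCO2)=P(c1ccccc1)(c1ccccc1)c1ccccc1 | intermediate
19 | (5R,10R)-10-methyl-7-(propan-2-yl)spiro[4.5]dec-6-en-1-one ethylene ketal | C1COC2(O1)CCC[C@@]23C=C(C(C)C)CC[C@H]3C | intermediate
20 | (5R,10R)-10-methyl-7-(propan-2-yl)spiro[4.5]dec-6-en-1-one | O=C1CCC[C@@]12C=C(C(C)C)CC[C@H]2C | intermediate
21 | (5R,10R)-10-methyl-2-methylidene-7-(propan-2-yl)spiro[4.5]dec-6-en-1-one | O=C1C(=C)CC[C@@]12C=C(C(C)C)CC[C@H]2C | intermediate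
22 | (1R,5R,10R)-10-methyl-2-methylidene-7-(propan-2-yl)spiro[4.5]dec-6-en-1-ol | O[C@@H]1C(=C)CC[C@@]12C=C(C(C)C)CC[C@H]2C | intermediate
23 | 2-fluoro-4,6-dimethoxybenzaldehyde | O=Cc1c(F)cc(OC)cc1OC | starting material
24 | sodium (1R,5R,10R)-10-methyl-2-methylidene-7-(propan-2-yl)spiro[4.5]dec-6-en-1-olate | [Na+].[O-][C@@H]1C(=C)CC[C@@]12C=C(C(C)C)CC[C@H]2C | intermediate
25 | 2-{[(1R,5R,10R)-10-methyl-2-methylidene-7-(propan-2-yl)spiro[4.5]dec-6-en-1-yl]oxy}-4,6-dimethoxybenzaldehyde | O=Cc1c(OC)cc(OC)cc1O[C@@H]1C(=C)CC[C@@]12C=C(C(C)C)CC[C@H]2C | intermediate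
26 | (1R,3a'S,6R,9a'R)-6',8'-dimethoxy-6,9a'-dimethyl-3-(propan-2-yl)-1',2',3a',9a'-tetrahydro-9'H-spiro[cyclohex-2-ene-1,3'-cyclopenta[b]chromen]-9'-one | O=C1c2c(OC)cc(OC)cc2O[C@@H]2[C@@]1(C)CC[C@@]21C=C(C(C)C)CC[C@H]1C | intermediate
27 | (1R,3a'S,6R,9'R,9a'R)-6',8'-dimethoxy-6,9a'-dimethyl-9'-(2-methylpropyl)-3-(propan-2-yl)-1',2',3a',9a'-tetrahydro-9'H-spiro[cyclohex-2-ene-1,3'-cyclopenta[b]chromen]-9'-ol | CC(C)C[C@]1(O)c2c(OC)cc(OC)cc2O[C@@H]2[C@@]1(C)CC[C@@]21C=C(C(C)C)CC[C@H]1C | intermediate
28 | (1R,3a'R,6R,9'R,9a'S)-6',8'-dimethoxy-6,9a'-dimethyl-9'-(2-methylpropyl)-3-(propan-2-yl)-1',2',3a',9a'-tetrahydro-9'H-spiro[cyclohex-2-ene-1,3'-cyclopenta[b]chromene] | CC(C)C[C@H]1c2c(OC)cc(OC)cc2O[C@@H]2[C@@]1(C)CC[C@@]21C=C(C(C)C)CC[C@H]1C | intermediate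
29 | (1R,3a'R,6R,9'R,9a'S)-6,9a'-dimethyl-9'-(2-methylpropyl)-3-(propan-2-yl)-1',2',3a',9a'-tetrahydro-9'H-spiro[cyclohex-2-ene-1,3'-cyclopenta[b]chromene]-6',8'-diol | CC(C)C[C@H]1c2c(O)cc(O)cc2O[C@@H]2[C@@]1(C)CC[C@@]21C=C(C(C)C)CC[C@H]1C | intermediate
30 | 5',7'-bis(dimethyliminiomethyl) derivative of 29, dichloride | CC(C)C[C@H]1c2c(O)c(C=[N+](C)C)c(O)c(C=[N+](C)C)c2O[C@@H]2[C@@]1(C)CC[C@@]21C=C(C(C)C)CC[C@H]1C.[Cl-].[Cl-] | intermediate
31 | (1R,3a'R,6R,9'R,9a'S)-6',8'-dihydroxy-6,9a'-dimethyl-9'-(2-methylpropyl)-3-(propan-2-yl)-1',2',3a',9a'-tetrahydro-9'H-spiro[cyclohex-2-ene-1,3'-cyclopenta[b]chromene]-5',7'-dicarbaldehyde | CC(C)C[C@H]1c2c(O)c(C=O)c(O)c(C=O)c2O[C@@H]2[C@@]1(C)CC[C@@]21C=C(C(C)C)CC[C@H]1C | target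

**Count and risks**

Total step count: 19. Longest linear sequence: 17 steps (steps 3 to 19, from 6); steps 1 and 2 are a two-step branch that joins at step 10.

Step 10 (proposed new method). What may go wrong: reduction or hydrogen abstraction of the primary radical before it adds to the vinylphosphonium salt, or protonation of the ylide before ring closure, so that only open-chain material forms. The fallback uses known chemistry and sets out from 10. Hydroboration with 9-BBN (borane 11) and B-alkyl Suzuki–Miyaura coupling with triflate 3 (Pd(dppf)Cl2, K3PO4) should give methyl (6S)-6-[(2R)-6-methyl-5-methylideneheptan-2-yl]-1,4-dioxaspiro[4.4]nonane-6-carboxylate F1. Reduction with i-Bu2AlH at −78 °C should stop at the hindered aldehyde (6R)-6-[(2R)-6-methyl-5-methylideneheptan-2-yl]-1,4-dioxaspiro[4.4]nonane-6-carbaldehyde F2. Wittig methylenation (Ph3P=CH2) should give the diene (6S)-6-ethenyl-6-[(2R)-6-methyl-5-methylideneheptan-2-yl]-1,4-dioxaspiro[4.4]nonane F3. Ring-closing metathesis with the second-generation Grubbs catalyst should then close the trisubstituted cyclohexene with loss of ethene and come back to the route at 19.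

Step 15. What may go wrong: slow formation of the acyl-anion equivalent from the doubly ortho-substituted, electron-rich aldehyde, so that thermal rearrangement of the allyl aryl ether takes over. The fallback sets out from 25. Addition of i-BuMgBr should give the benzylic alcohol 1-(2-{[(1R,5R,10R)-10-methyl-2-methylidene-7-(propan-2-yl)spiro[4.5]dec-6-en-1-yl]oxy}-4,6-dimethoxyphenyl)-3-methylbutan-1-ol F4 (either epimer), and DMP oxidation the aryl ketone 1-(2-{[(1R,5R,10R)-10-methyl-2-methylidene-7-(propan-2-yl)spiro[4.5]dec-6-en-1-yl]oxy}-4,6-dimethoxyphenyl)-3-methylbutan-1-one F5. A hydrogen-atom-transfer radical cyclisation (Fe(acac)3, PhSiH3, EtOH, 60 °C) should follow, in which the tertiary C-2 radical formed from the methylidene group adds to the ketone carbonyl on the face of the ether oxygen. The fallback comes back at 27, so step 16 is not needed.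

Step 14. What may go wrong: slow substitution by the hindered alkoxide and competing hydride transfer from the allylic alkoxide to the aldehyde. The fallback sets out from 22. The lithium alkoxide (LiN(SiMe3)2, toluene) and the more electrophilic 2,4,6-trifluorobenzaldehyde should react ortho to the formyl group, lithium bridging alkoxide and carbonyl oxygen, to give 2,4-difluoro-6-{[(1R,5R,10R)-10-methyl-2-methylidene-7-(propan-2-yl)spiro[4.5]dec-6-en-1-yl]oxy}benzaldehyde F6. NaOMe in MeOH/THF should then replace both remaining fluorides and come back at 25.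

**Further compounds**

F1 | step 10 | methyl (6S)-6-[(2R)-6-methyl-5-methylideneheptan-2-yl]-1,4-dioxaspiro[4.4]nonane-6-carboxylate | C=C(C(C)C)CC[C@@H](C)[C@@]1(C(=O)OC)CCCC12OCCO2
F2 | step 10 | (6R)-6-[(2R)-6-methyl-5-methylideneheptan-2-yl]-1,4-dioxaspiro[4.4]nonane-6-carbaldehyde | C=C(C(C)C)CC[C@@H](C)[C@@]1(C=O)CCCC12OCCO2
F3 | step 10 | (6S)-6-ethenyl-6-[(2R)-6-methyl-5-methylideneheptan-2-yl]-1,4-dioxaspiro[4.4]nonane | C=C(C(C)C)CC[C@@H](C)[C@@]1(C=C)CCCC12OCCO2
F4 | step 15 | 1-(2-{[(1R,5R,10R)-10-methyl-2-methylidene-7-(propan-2-yl)spiro[4.5]dec-6-en-1-yl]oxy}-4,6-dimethoxyphenyl)-3-methylbutan-1-ol | CC(C)CC(O)c1c(OC)cc(OC)cc1O[C@@H]1C(=C)CC[C@@]12C=C(C(C)C)CC[C@H]2C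
F5 | step 15 | 1-(2-{[(1R,5R,10R)-10-methyl-2-methylidene-7-(propan-2-yl)spiro[4.5]dec-6-en-1-yl]oxy}-4,6-dimethoxyphenyl)-3-methylbutan-1-one | CC(C)CC(=O)c1c(OC)cc(OC)cc1O[C@@H]1C(=C)CC[C@@]12C=C(C(C)C)CC[C@H]2C
F6 | step 14 | 2,4-difluoro-6-{[(1R,5R,10R)-10-methyl-2-methylidene-7-(propan-2-yl)spiro[4.5]dec-6-en-1-yl]oxy}benzaldehyde | O=Cc1c(F)cc(F)cc1O[C@@H]1C(=C)CC[C@@]12C=C(C(C)C)CC[C@H]2C
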